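(The numbers are those of an exercise; the run is a simulation.)

We follow one molecule of D.

    D ⇌ X, rate k1*(cs1 - [X]) while solid is left; crystals form when [X] > cs1 (cs1 = 9.2 mM, k1 = 1.87 × 10⁻⁵ s⁻¹)
    L → Z (k2 = 6.84 × 10⁻⁴ s⁻¹)
    J + Z → J.Z (k3 = 5.33 × 10⁻⁴ M⁻¹ s⁻¹)
    X → J (k4 = 1.63 × 10⁻⁵ s⁻¹)

D 0.20 M; L 1.50 equiv; time 2.5 d

- D is a solid; its amount is given per volume of the solution
- at the start none of D is in solution
- run time (flask): 2.5 d

- the J.Z standing at 2.5 d, as a percentage of the D charged
- the change that raises the amount of J.Z at 2.5 d, in percent of the D charged most ("none" if none brings more than 2 percentage points) (east / south-east / north-east / none)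
- amount of J.Z at 2.5 d, in percent of the D charged, after north-east

**Two flasks.** Beside the flask stands a neighbour with 0.50 M of D, the same equivalents of L and the same time. In both, step 1 can deliver at most 37.2 mM even into an empty solution, less than the 0.20 M charged in the flask, so solid stays in both and the rate law of step 1 contains no term for the charge.

**One molecule.** Once dissolved as X, the molecule becomes J with a half-life of 0.49 d. L has become Z far sooner, with a half-life of 0.28 h. J then meets Z in a pseudo-first-order step of at least 1.07 × 10⁻⁴ s⁻¹, faster than the 1.63 × 10⁻⁵ s⁻¹ of X, so J waits only briefly.

**The feed.** X rises until filling balances draining, at 4.92 mM, after a lag of 7.94 h. The amount passing from X to J by the end is then 15.0 mM; we call this the feed. It contains neither D's charge nor L, so both flasks receive the same molar feed, and the neighbour's percentage is 0.400 of the flask's.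

**Our reckoning.** In the flask the feed is 7.51% of the D charged, and J.Z stands slightly below that by the J still waiting. Doubling the dissolution coefficient gives a feed of 10.3%. Doubling the solubility doubles the feed and more L leaves it unchanged, so the best change is south-east.

The forecast, a little under our feed, gives 7.2%, 9.95% after north-east, and south-east as best, on this ground: “The bottleneck is dissolution plus X → J.”

**The result.** The flask gives 7.25%, 9.96% after north-east, and south-east as best. J standing in the flask at 2.50 d is 0.263% of the D charged, and the feed less that J comes to 7.24%. In the neighbour the same feed is 3.00% of its D, J stands at 0.0409%, and J.Z stands at 2.96%.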